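Remark on the chemistry: the target has no stereogenic element, so no SMILES string carries a stereodescriptor; "isopropyl" stands for propan-2-yl throughout.

## Analysis of the target

The target is a linear triaryl diether of three six-membered carbocycles: ring A is a 2-isopropyl-4-methoxy-5-methylphenyl unit (A1 oxygen, A2 isopropyl, A4 methoxy, A5 methyl), ring B a pentasubstituted benzene (B1 oxygen to ring A, B2 methyl, B3 methoxy, B4 hydrogen, B5 isopropyl, B6 oxygen to ring C) and ring C a 1,4-benzoquinone (C1 ether oxygen, C2 methyl, C3 carbonyl, C4 hydrogen, C5 isopropyl, C6 carbonyl). There is no stereocentre, and the crowded ethers are not expected to give separable rotamers, so no stereocontrol is needed. All three rings carry the para-cymene carbon pattern, and rings B and C share the same 1,2,4-trioxygenation (B1/B3/B6 and C1/C3/C6), so one building block can serve both. The aryloxyquinone of ring C is a vinylogous ester, open to nucleophiles, bases and reductants, and has to be unveiled last. Rings A and B are electron-rich and each is para-dioxygenated (A1/A4 and B3/B6), so a strong one-electron oxidant could turn them into quinones as well; the final oxidation must recognise ring C by more than its oxygen pattern. The difficulty lies in the two ethers: A1–O–B1 has three ortho substituents (A2 isopropyl, B2 methyl, B6 oxygen) and B6–O–C1 has four (B5 isopropyl, B1 aryloxy, C2 methyl, C6 oxygen), and ring B has no acceptor group for nucleophilic aromatic substitution. The strategy rests on the B6–O bond: B6 becomes the electrophile by carrying a trivalent iodine, and the oxygen arrives as a ring C phenoxide, so the most crowded bond forms by ligand coupling at iodine.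

## Retrosynthetic reasoning

**26 to 25.** The two carbonyl groups of ring C are taken back to the para-methoxyphenol 25 (C6 hydroxyl, C3 methoxy). A free phenol is oxidised by a trivalent iodine reagent under conditions that leave the aryl ethers of rings A and B alone. A fully methylated ring C would instead have to be told apart from two other para-dioxygenated rings by a one-electron oxidant, which is not secure. The forward step must bring a new oxygen to C3, expel the methyl group and keep the C1–O ether.

**25 to 24.** The C6 hydroxyl is masked as a methoxymethyl ether in 24. The acetal survives strong base and is removed by acid without touching methyl or diaryl ethers. It is also the group that directs the metalation used to make the phenol building block.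

**24 to 22 and 14.** The B6–O bond is cut so that ring B is the electrophile and ring C the nucleophile. Cutting on the other side of the oxygen, at C1, would need ring C as a quinone electrophile and the hindered, easily oxidised B6 oxygen of 17 as the nucleophile, which invites conjugate addition at C4 and electron transfer. Cutting at B6 with normal polarity fails because ring B is electron-rich and doubly ortho-substituted. The iodonium salt 22 reverses the polarity of B6, and the small potassium phenoxide 14 is the nucleophile. The forward step must transfer the ring B aryl rather than the auxiliary aryl, and only to oxygen.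

**14 to 10.** The potassium salt 14 is traced to phenol 10 by one deprotonation. Made in a single batch with a slight deficit of base and freed of tert-butanol, it is a nucleophile of known stoichiometry that carries no free alkoxide into either arylation.

**22 to 20 and 11.** The iodine–aryl bond to the 2,4,6-trimethoxyphenyl group is cut. Oxidation of iodide 20 to trivalent iodine, followed by electrophilic substitution of arene 11, builds the salt in one flask. Arene 11 is chosen because its aryl group is the most reluctant to migrate later.

**20 to 19 to 18 to 17.** The C–I bond at B6 is traced to a C–B bond and then to the C–O bond of phenol 17 through triflate 18. Oxygen is the natural substituent at B6 in this ring system. Each exchange is at the ipso carbon, so the position of iodine is fixed by the position of the hydroxyl.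

**17 to 16 to 14 and 13.** The A1–O bond is cut after unmasking the B6 oxygen. Because rings B and C have the same substitution pattern, the phenoxide 14 that provides ring C also provides ring B. Its phenoxide oxygen becomes the B1 oxygen and its acetal oxygen becomes the B6 oxygen. Ring A arrives as the iodonium salt 13, so both ethers come from one reaction type and one nucleophile.

**13 to 3 and 11.** As for 22, the auxiliary aryl–iodine bond is cut back to aryl iodide 3.

**10 to 7 to 6.** The hydroxyl of 10 is removed retrosynthetically at the only ring position ortho to the acetal of 7. Directed metalation places it there, between the acetal oxygen and the methyl group. 7 is the protected form of phenol 6.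

**6 to 3 to 2 to 1.** The hydroxyl of 6 replaces the iodine of 3, which sits para to the methoxy group of 2, the methyl ether of 1. Iodide 3 is thus the branch point: it gives ring A as an electrophile and, after hydroxylation, rings B and C as nucleophiles.

## Alternatives that were turned down

**Alternative 1:** The disconnection runs through ring A itself, across A5–A6 and A2–A3, with the A1 oxygen already attached to a three-carbon piece. In the forward key step TiCl4 joins the 1,3-bis(silyloxy)diene A2 and the 2-aryloxy-3-silyloxyenone A3 in a formal [3+3] cyclocondensation that closes ring A as the salicylate A1.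
- For it: the ether oxygen is already in place in A3, put there by a simple O-alkylation before ring A exists, so the first crowded diaryl ether coupling is avoided. Every ring A substituent is fixed by the connectivity of two acyclic pieces. On these two points it is stronger than the chosen route.
- Against it: it assembles a benzene ring that carvacrol (1) supplies ready-made. A1 still needs O-methylation, hydrolysis of a doubly ortho-flanked ester, protodecarboxylation and debenzylation before it reaches the stage of 17. The cyclisation has to occur at an isopropyl ketone beside a bulky aryloxy group under a Lewis acid that also threatens the benzyl ether. The B6–O–C1 bond is left unsolved.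
- Comparison: the chosen route reaches 17 from 10 in three steps and uses the same reaction for the harder ether.

**Alternative 2:** The disconnection is the A1 oxygen–B1 bond between two molecules of one phenol. In the forward key step 4-methoxythymol A4 (the same compound as 6) is oxidised at a carbon anode, and the phenoxyl oxygen of one molecule bonds to the free ortho carbon of another to give the AB phenol A5 (identical with 17).
- For it: one step, no protecting groups and no stoichiometric reagent. In step count to the AB phenol it is clearly stronger than the chosen route (one step from 6 against six operations).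
- Against it: the phenoxyl radical has spin density on oxygen, on the ortho carbon and on the methoxy-bearing para carbon. Ortho C–C coupling and attack at the para carbon with loss of the methyl group therefore compete with O–C coupling. A5 is more electron-rich than A4 and is oxidised further at the working potential. Nothing in the substrate decides among these paths. The B6–O–C1 bond again remains.
- Comparison: the chosen strategy offers ethers whose two partners are defined by an iodine and a hydroxyl group, and its phenol 10 is needed for ring C in any case.

**Alternative 3:** The disconnection is the A1–O bond, with ring A as a carbene equivalent. In the forward key step Rh2(OAc)4 converts the para-quinone diazide A6, derived from 1, into a carbenoid at the carbon that becomes A1. This inserts into the O–H bond of the ring B phenol A7 and, after tautomerisation, gives the diaryl ether A8 with a free ring A hydroxyl.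
- For it: neutral conditions at room temperature, and a bond formation through an oxonium ylide with an early transition state that is little affected by ortho groups. A8 needs only O-methylation. In mildness it is at least equal to the iodonium arylation.
- Against it: the electrophilic carbenoid can also attack the free B4 position of the electron-rich ring of A7 or its benzyl ether (ylide formation, benzylic C–H insertion). A6 requires nitrosation, reduction and diazotisation and is a hazardous diazo compound. The second, harder ether is again left open.
- Comparison: the number of steps to the first ether is about the same. The chosen route uses one reaction type and one phenol for both ethers and avoids diazo chemistry.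

Key step: step 14

## Route

Step 1
Reactants: 1 carvacrol (5-isopropyl-2-methylphenol)
Product: 2 carvacrol methyl ether (4-isopropyl-2-methoxy-1-methylbenzene)
Conditions: MeI, K2CO3, acetone, reflux
Reagents that add atoms: iodomethane, CI
Why: Williamson O-methylation of the phenoxide; there is no competing nucleophilic site.

Step 2
Reactants: 2 carvacrol methyl ether
Product: 3 1-iodo-2-isopropyl-4-methoxy-5-methylbenzene
Conditions: NIS, TFA (cat.), MeCN, rt
Reagents that add atoms: N-iodosuccinimide, O=C1CCC(=O)N1I
Why: Electrophilic aromatic iodination; the methoxy group directs para, and the only other activated position lies between methoxy and isopropyl and is more hindered.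

Step 3
Reactants: 3 1-iodo-2-isopropyl-4-methoxy-5-methylbenzene
Product: 6 4-methoxythymol (2-isopropyl-4-methoxy-5-methylphenol), via aryllithium 4 (not isolated), via dimethyl arylboronate 5 (not isolated)
Conditions: n-BuLi, THF, −78 °C; B(OMe)3, −78 °C to rt; H2O2, aq NaOH, 0 °C to rt
Reagents that add atoms: hydrogen peroxide, OO (phenol oxygen); n-butyllithium, [Li]CCCC (lithium of intermediate 4 only); trimethyl borate, COB(OC)OC (boron and methoxy groups of intermediate 5 only)
Why: Iodine–lithium exchange, borylation and oxidative 1,2-shift of the aryl group from boron to oxygen (ipso-hydroxylation) should put the hydroxyl exactly where the iodine was, so the phenol is obtained without regioisomers.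

Step 4
Reactants: 6 4-methoxythymol
Product: 7 1-isopropyl-5-methoxy-2-(methoxymethoxy)-4-methylbenzene
Conditions: MOMCl, i-Pr2NEt, CH2Cl2, 0 °C to rt
Reagents that add atoms: chloromethyl methyl ether, COCCl
Why: O-alkylation of the phenol to the methoxymethyl acetal, which serves as directing group in step 5 and as acid-labile protection later.

Step 5
Reactants: 7 1-isopropyl-5-methoxy-2-(methoxymethoxy)-4-methylbenzene
Product: 10 3-isopropyl-5-methoxy-2-(methoxymethoxy)-6-methylphenol, via aryllithium 8 (not isolated), via dimethyl arylboronate 9 (not isolated)
Conditions: s-BuLi, TMEDA, THF, −78 °C; B(OMe)3, −78 °C to rt; H2O2, aq NaOH, 0 °C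
Reagents that add atoms: hydrogen peroxide, OO (phenol oxygen); sec-butyllithium, [Li]C(C)CC (lithium of intermediate 8 only); trimethyl borate, COB(OC)OC (boron and methoxy groups of intermediate 9 only)
Why: Directed ortho-metalation; the acetal chelates lithium and has only one free ortho position, between itself and the methyl group, whereas the other ring hydrogen sits between a weaker methoxy director and isopropyl. Borylation–oxidation then turns C–Li into C–OH.

Step 6
Reactants: 3 1-iodo-2-isopropyl-4-methoxy-5-methylbenzene; 11 1,3,5-trimethoxybenzene
Product: 13 (2-isopropyl-4-methoxy-5-methylphenyl)(2,4,6-trimethoxyphenyl)iodonium 4-methylbenzenesulfonate, via hydroxy(tosyloxy)iodoarene 12 (not isolated)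
Conditions: mCPBA, TsOH·H2O, MeCN, rt to 50 °C; then 11, rt
Reagents that add atoms: 4-methylbenzenesulfonic acid monohydrate, Cc1ccc(S(=O)(=O)O)cc1.O (tosylate counter-ion); 3-chloroperbenzoic acid, OOC(=O)c1cccc(Cl)c1 (hydroxyl oxygen of intermediate 12 only)
Why: One-pot diaryliodonium synthesis: the peracid oxidises the aryl iodide to the trivalent hydroxy(tosyloxy)iodane, which is then attacked by the very nucleophilic arene 11 in an electrophilic aromatic substitution at iodine.

Step 7
Reactants: 10 3-isopropyl-5-methoxy-2-(methoxymethoxy)-6-methylphenol
Product: 14 potassium 3-isopropyl-5-methoxy-2-(methoxymethoxy)-6-methylphenolate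
Conditions: KOtBu (0.97 equiv), THF, 0 °C to rt, Ar; evaporation, co-evaporation with toluene, high vacuum; stored under Ar
Reagents that add atoms: potassium tert-butoxide, CC(C)(C)[O-].[K+]
Why: Brønsted acid–base reaction; the phenol is far more acidic than tert-butanol, so deprotonation should be complete and the alcohol leaves with the solvent. The slight deficit of base ensures that no tert-butoxide reaches the iodonium salts, and one batch of the salt serves both arylations (steps 8 and 14).

Step 8
Reactants: 14 potassium 3-isopropyl-5-methoxy-2-(methoxymethoxy)-6-methylphenolate; 13 ring A iodonium tosylate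
Product: 16 1-isopropyl-3-(2-isopropyl-4-methoxy-5-methylphenoxy)-5-methoxy-2-(methoxymethoxy)-4-methylbenzene, via aryloxyiodane 15 (not isolated)
Conditions: 14 (1.1 equiv), THF, rt to 40 °C
Reagents that add atoms: none
Why: Transition-metal-free O-arylation of a phenoxide with a diaryliodonium salt by ligand exchange and ligand coupling at trivalent iodine. The 2,4,6-trimethoxyphenyl group is the more electron-rich aryl and should stay on iodine, and the absence of free alkoxide avoids aryne formation at the one ortho hydrogen (A6) of the ring A aryl.

Step 9
Reactants: 16 ring AB ether with B6 methoxymethyl ether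
Product: 17 2-isopropyl-6-(2-isopropyl-4-methoxy-5-methylphenoxy)-4-methoxy-5-methylphenol (AB phenol)
Conditions: conc. HCl (cat.), MeOH, 50 °C
Reagents that add atoms: none
Why: Acid-catalysed acetal methanolysis; aryl methyl ethers and the diaryl ether are inert under these conditions.

Step 10
Reactants: 17 AB phenol
Product: 18 2-isopropyl-6-(2-isopropyl-4-methoxy-5-methylphenoxy)-4-methoxy-5-methylphenyl trifluoromethanesulfonate
Conditions: Tf2O, pyridine, CH2Cl2, 0 °C to rt
Reagents that add atoms: trifluoromethanesulfonic anhydride, O=S(=O)(OS(=O)(=O)C(F)(F)F)C(F)(F)F
Why: O-sulfonylation of the phenol; 2,6-disubstituted phenols are triflated under these standard conditions because the electrophile is small and very reactive.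

Step 11
Reactants: 18 AB triflate
Product: 19 2-[2-isopropyl-6-(2-isopropyl-4-methoxy-5-methylphenoxy)-4-methoxy-5-methylphenyl]-4,4,5,5-tetramethyl-1,3,2-dioxaborolane
Conditions: B2pin2, Pd(OAc)2, SPhos, KOAc, 1,4-dioxane, 100 °C
Reagents that add atoms: bis(pinacolato)diboron, CC1(C)OB(B2OC(C)(C)C(C)(C)O2)OC1(C)C
Why: Miyaura borylation: zerovalent palladium formed from Pd(OAc)2 and the bulky, electron-rich biaryl phosphine inserts into the C–OTf bond, acetate-assisted transmetalation with the diboron follows, and reductive elimination gives the arylboronate. This ligand class is the one used for doubly ortho-substituted substrates.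

Step 12
Reactants: 19 AB pinacol boronate
Product: 20 2-iodo-1-isopropyl-3-(2-isopropyl-4-methoxy-5-methylphenoxy)-5-methoxy-4-methylbenzene
Conditions: NaI, TsN(Cl)Na·3H2O (chloramine-T trihydrate), THF/H2O, rt
Reagents that add atoms: sodium iodide, [Na+].[I-]
Why: Electrophilic ipso-iododeboronation; the electrophilic iodine formed in situ attacks the boron-bearing carbon, which is para to the B3 methoxy group and therefore the most nucleophilic site, so iodine should end up only at B6.

Step 13
Reactants: 20 AB iodide; 11 1,3,5-trimethoxybenzene
Product: 22 [2-isopropyl-6-(2-isopropyl-4-methoxy-5-methylphenoxy)-4-methoxy-5-methylphenyl](2,4,6-trimethoxyphenyl)iodonium 4-methylbenzenesulfonate, via hydroxy(tosyloxy)iodoarene 21 (not isolated)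
Conditions: mCPBA, TsOH·H2O, MeCN, rt to 40 °C; then 11, rt
Reagents that add atoms: 4-methylbenzenesulfonic acid monohydrate, Cc1ccc(S(=O)(=O)O)cc1.O (tosylate counter-ion); 3-chloroperbenzoic acid, OOC(=O)c1cccc(Cl)c1 (hydroxyl oxygen of intermediate 21 only)
Why: Same one-pot oxidation and arylation at iodine as in step 6. Arene 11 is far more nucleophilic than any open position of rings A and B and, with tosylic acid rather than a superacid as activator, should capture the trivalent iodine before ring A can.

Step 14
Reactants: 22 ring AB iodonium tosylate; 14 potassium 3-isopropyl-5-methoxy-2-(methoxymethoxy)-6-methylphenolate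
Product: 24 1-isopropyl-3-(2-isopropyl-4-methoxy-5-methylphenoxy)-2-[3-isopropyl-5-methoxy-2-(methoxymethoxy)-6-methylphenoxy]-5-methoxy-4-methylbenzene, via aryloxyiodane 23 (not isolated)
Conditions: 14 (1.2 equiv), THF/toluene, rt to 60 °C
Reagents that add atoms: none
Why: The phenoxide 14 replaces tosylate on the trivalent iodine of 22 and gives the T-shaped aryloxy(diaryl)iodane 23, in which the oxygen and one aryl group share the three-centre four-electron axis. Ligand coupling between the oxygen and the ipso carbon B6 then forms the B6–O bond through a three-membered transition state and releases the auxiliary as its aryl iodide, with iodine returning to the monovalent state. The closest known reaction type is the transition-metal-free O-arylation of alkali phenoxides with diaryliodonium salts, which has been used for diaryl ethers substituted at all four ortho positions. No ring is closed and no stereocentre is created. The step needs the ring B aryl, not the 2,4,6-trimethoxyphenyl group, to move to oxygen: the ipso carbon of the auxiliary carries two ortho and one para methoxy donor and accepts the incoming electron density far less readily than B6, so it should stay on iodine. The oxygen must arrive at B6 and nowhere else: both neighbours of B6 (B1 and B5) are substituted, so no aryne can form and ipso substitution is the only path. O-arylation rather than C-arylation of 14 is secured because both ortho positions of the phenoxide are blocked by methyl and by the acetal oxygen. Crowding hampers oxidative addition and reductive elimination at copper or palladium, but it matters less here because both partners are already bound to one iodine atom before the bond forms.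

Step 15
Reactants: 24 triaryl diether with C6 methoxymethyl ether
Product: 25 6-isopropyl-2-[2-isopropyl-6-(2-isopropyl-4-methoxy-5-methylphenoxy)-4-methoxy-5-methylphenoxy]-4-methoxy-3-methylphenol
Conditions: conc. HCl (cat.), MeOH/THF, 50 °C
Reagents that add atoms: none
Why: Acid-catalysed acetal methanolysis as in step 9; it frees the only hydroxyl of the molecule, on ring C.

Step 16
Reactants: 25 ring C para-methoxyphenol
Product: 26 2-[2-isopropyl-6-(2-isopropyl-4-methoxy-5-methylphenoxy)-4-methoxy-5-methylphenoxy]-6-isopropyl-3-methyl-1,4-benzoquinone (target)
Conditions: PhI(OAc)2, MeCN/H2O (2:1), 0 °C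
Reagents that add atoms: water, O
Why: Oxidative demethylation of a para-methoxyphenol: the phenol binds the trivalent iodine and is oxidised by two electrons, water adds to the para carbon C3 that bears the methoxy group, and loss of methanol gives the quinone. Rings A and B have no free hydroxyl and should not be attacked by this oxidant.

## Compound list

1 | carvacrol (5-isopropyl-2-methylphenol) | Cc1ccc(C(C)C)cc1O | starting material
2 | carvacrol methyl ether (4-isopropyl-2-methoxy-1-methylbenzene) | COc1cc(C(C)C)ccc1C | intermediate
3 | 1-iodo-2-isopropyl-4-methoxy-5-methylbenzene | COc1cc(C(C)C)c(I)cc1C | intermediate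
4 | (2-isopropyl-4-methoxy-5-methylphenyl)lithium | [Li]c1cc(C)c(OC)cc1C(C)C | intermediate
5 | dimethyl (2-isopropyl-4-methoxy-5-methylphenyl)boronate | COB(OC)c1cc(C)c(OC)cc1C(C)C | intermediate
6 | 4-methoxythymol (2-isopropyl-4-methoxy-5-methylphenol) | COc1cc(C(C)C)c(O)cc1C | intermediate
7 | 1-isopropyl-5-methoxy-2-(methoxymethoxy)-4-methylbenzene | COCOc1cc(C)c(OC)cc1C(C)C | intermediate
8 | [3-isopropyl-5-methoxy-2-(methoxymethoxy)-6-methylphenyl]lithium | [Li]c1c(C)c(OC)cc(C(C)C)c1OCOC | intermediate
9 | dimethyl [3-isopropyl-5-methoxy-2-(methoxymethoxy)-6-methylphenyl]boronate | COB(OC)c1c(C)c(OC)cc(C(C)C)c1OCOC | intermediate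
10 | 3-isopropyl-5-methoxy-2-(methoxymethoxy)-6-methylphenol | COCOc1c(O)c(C)c(OC)cc1C(C)C | intermediate
11 | 1,3,5-trimethoxybenzene | COc1cc(OC)cc(OC)c1 | starting material
12 | 1-[hydroxy(tosyloxy)iodo]-2-isopropyl-4-methoxy-5-methylbenzene | Cc1ccc(S(=O)(=O)OI(O)c2cc(C)c(OC)cc2C(C)C)cc1 | intermediate
13 | (2-isopropyl-4-methoxy-5-methylphenyl)(2,4,6-trimethoxyphenyl)iodonium 4-methylbenzenesulfonate | COc1cc(OC)c([I+]c2cc(C)c(OC)cc2C(C)C)c(OC)c1.Cc1ccc(S(=O)(=O)[O-])cc1 | intermediate
14 | potassium 3-isopropyl-5-methoxy-2-(methoxymethoxy)-6-methylphenolate | COCOc1c([O-])c(C)c(OC)cc1C(C)C.[K+] | intermediate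
15 | (2-isopropyl-4-methoxy-5-methylphenyl)[3-isopropyl-5-methoxy-2-(methoxymethoxy)-6-methylphenoxy](2,4,6-trimethoxyphenyl)iodane | COCOc1c(OI(c2cc(C)c(OC)cc2C(C)C)c2c(OC)cc(OC)cc2OC)c(C)c(OC)cc1C(C)C | intermediate
16 | 1-isopropyl-3-(2-isopropyl-4-methoxy-5-methylphenoxy)-5-methoxy-2-(methoxymethoxy)-4-methylbenzene | COCOc1c(Oc2cc(C)c(OC)cc2C(C)C)c(C)c(OC)cc1C(C)C | intermediate
17 | 2-isopropyl-6-(2-isopropyl-4-methoxy-5-methylphenoxy)-4-methoxy-5-methylphenol (AB phenol) | COc1cc(C(C)C)c(Oc2c(C)c(OC)cc(C(C)C)c2O)cc1C | intermediate
18 | 2-isopropyl-6-(2-isopropyl-4-methoxy-5-methylphenoxy)-4-methoxy-5-methylphenyl trifluoromethanesulfonate | COc1cc(C(C)C)c(Oc2c(C)c(OC)cc(C(C)C)c2OS(=O)(=O)C(F)(F)F)cc1C | intermediate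
19 | 2-[2-isopropyl-6-(2-isopropyl-4-methoxy-5-methylphenoxy)-4-methoxy-5-methylphenyl]-4,4,5,5-tetramethyl-1,3,2-dioxaborolane | COc1cc(C(C)C)c(Oc2c(C)c(OC)cc(C(C)C)c2B2OC(C)(C)C(C)(C)O2)cc1C | intermediate
20 | 2-iodo-1-isopropyl-3-(2-isopropyl-4-methoxy-5-methylphenoxy)-5-methoxy-4-methylbenzene | COc1cc(C(C)C)c(Oc2c(C)c(OC)cc(C(C)C)c2I)cc1C | intermediate
21 | 2-[hydroxy(tosyloxy)iodo]-1-isopropyl-3-(2-isopropyl-4-methoxy-5-methylphenoxy)-5-methoxy-4-methylbenzene | Cc1ccc(S(=O)(=O)OI(O)c2c(C(C)C)cc(OC)c(C)c2Oc2cc(C)c(OC)cc2C(C)C)cc1 | intermediate
22 | [2-isopropyl-6-(2-isopropyl-4-methoxy-5-methylphenoxy)-4-methoxy-5-methylphenyl](2,4,6-trimethoxyphenyl)iodonium 4-methylbenzenesulfonate | COc1cc(OC)c([I+]c2c(C(C)C)cc(OC)c(C)c2Oc2cc(C)c(OC)cc2C(C)C)c(OC)c1.Cc1ccc(S(=O)(=O)[O-])cc1 | intermediate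
23 | [2-isopropyl-6-(2-isopropyl-4-methoxy-5-methylphenoxy)-4-methoxy-5-methylphenyl][3-isopropyl-5-methoxy-2-(methoxymethoxy)-6-methylphenoxy](2,4,6-trimethoxyphenyl)iodane | COCOc1c(OI(c2c(C(C)C)cc(OC)c(C)c2Oc2cc(C)c(OC)cc2C(C)C)c2c(OC)cc(OC)cc2OC)c(C)c(OC)cc1C(C)C | intermediate
24 | 1-isopropyl-3-(2-isopropyl-4-methoxy-5-methylphenoxy)-2-[3-isopropyl-5-methoxy-2-(methoxymethoxy)-6-methylphenoxy]-5-methoxy-4-methylbenzene | COc1cc(C(C)C)c(Oc2c(C)c(OC)cc(C(C)C)c2Oc2c(C)c(OC)cc(C(C)C)c2OCOC)cc1C | intermediate
25 | 6-isopropyl-2-[2-isopropyl-6-(2-isopropyl-4-methoxy-5-methylphenoxy)-4-methoxy-5-methylphenoxy]-4-methoxy-3-methylphenol | COc1cc(C(C)C)c(Oc2c(C)c(OC)cc(C(C)C)c2Oc2c(C)c(OC)cc(C(C)C)c2O)cc1C | intermediate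
26 | 2-[2-isopropyl-6-(2-isopropyl-4-methoxy-5-methylphenoxy)-4-methoxy-5-methylphenoxy]-6-isopropyl-3-methyl-1,4-benzoquinone | COc1cc(C(C)C)c(Oc2c(C)c(OC)cc(C(C)C)c2OC2=C(C)C(=O)C=C(C(C)C)C2=O)cc1C | target

## Step count and risks

Total step count: 16. Longest linear sequence: 15 steps (1–5, then 7–16); step 6 is the only branch, from 3.

Least certain steps:

**Step 14 (key step).** Ligand coupling may be slow at a carbon and an oxygen that together carry four ortho substituents. The aryloxyiodane could then decay by homolysis back to the aryl iodide, or the auxiliary aryl could be transferred instead. Fallback, with the polarity of the B6–O–C1 bond formation reversed: 6 is brominated ortho to its hydroxyl (N-bromosuccinimide, MeCN, 0 °C) to give 2-bromo-6-isopropyl-4-methoxy-3-methylphenol F1. PhI(OAc)2 in aqueous MeCN should oxidise this to 2-bromo-6-isopropyl-3-methyl-1,4-benzoquinone F2. Phenol 17 (K2CO3, DMF, rt) would then displace bromide from F2 by conjugate addition–elimination. This fallback sets out from 17 and 6 and comes back to the route at 26.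

**Step 13.** The freshly formed trivalent iodine at B6 may attack A6 of the neighbouring ring A intramolecularly, closing a six-membered cyclic iodonium, or the peracid may oxidise the electron-rich rings before arene 11 is added. Fallback, separating oxidation from aryl transfer and avoiding strong acid: 20 is oxidised with NaBO3·4H2O in acetic acid at 40 °C to 2-(diacetoxyiodo)-1-isopropyl-3-(2-isopropyl-4-methoxy-5-methylphenoxy)-5-methoxy-4-methylbenzene F3. This is stirred with an excess of 11 in 2,2,2-trifluoroethanol at rt, so that the strongest nucleophile is present from the moment the iodane is activated, and should give [2-isopropyl-6-(2-isopropyl-4-methoxy-5-methylphenoxy)-4-methoxy-5-methylphenyl](2,4,6-trimethoxyphenyl)iodonium acetate F4. F4 takes the place of 22 in step 14 and reacts there with 14. The fallback sets out from 20 and comes back at 24.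

**Step 11.** Transmetalation at the carbon flanked by isopropyl and aryloxy may be slow enough that reduction of the C–O bond to C–H, or hydrolysis of the triflate, takes over. Fallback, using a base-free tin transfer and a clean tin–iodine exchange: 18 is treated with Me3SnSnMe3, Pd(PPh3)4 and LiCl in 1,4-dioxane at 100 °C to give [2-isopropyl-6-(2-isopropyl-4-methoxy-5-methylphenoxy)-4-methoxy-5-methylphenyl]trimethylstannane F5. Iodine in CH2Cl2 at 0 °C then cleaves the C–Sn bond. The fallback sets out from 18 and comes back at 20, replacing steps 11 and 12.

**Step 8.** The same ligand coupling as in the key step, on a less crowded pair. Slow coupling could give way to decomposition of the salt or to transfer of the auxiliary aryl. Fallback, copper catalysis from the aryl iodide in place of trivalent iodine: 3 and 10 are coupled in an Ullmann ether synthesis (CuI, picolinic acid, K3PO4, DMSO, 90 °C), which tolerates ortho substituents on both partners. The fallback sets out from 3 and 10 and comes back at 16; it makes no new compound.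

**Step 5.** Deprotonation may stray to the methyl group beside the ring methoxy (lateral metalation) or to the ring position between methoxy and isopropyl, leading to regioisomeric products. Fallback, electrophilic ortho-functionalisation directed by the free phenol: 6 is formylated ortho to its hydroxyl (MgCl2, Et3N, paraformaldehyde, MeCN, reflux) to give 2-hydroxy-3-isopropyl-5-methoxy-6-methylbenzaldehyde F6. Protection (MOMCl, i-Pr2NEt, CH2Cl2) gives 3-isopropyl-5-methoxy-2-(methoxymethoxy)-6-methylbenzaldehyde F7. Baeyer–Villiger oxidation (mCPBA, CH2Cl2) gives 3-isopropyl-5-methoxy-2-(methoxymethoxy)-6-methylphenyl formate F8, and hydrolysis with KOH in aqueous MeOH releases the phenol. The fallback sets out from 6 and comes back at 10.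

## Further compounds

F1 | step 14 | 2-bromo-6-isopropyl-4-methoxy-3-methylphenol | COc1cc(C(C)C)c(O)c(Br)c1C
F2 | step 14 | 2-bromo-6-isopropyl-3-methyl-1,4-benzoquinone | CC1=C(Br)C(=O)C(C(C)C)=CC1=O
F3 | step 13 | 2-(diacetoxyiodo)-1-isopropyl-3-(2-isopropyl-4-methoxy-5-methylphenoxy)-5-methoxy-4-methylbenzene | CC(=O)OI(OC(C)=O)c1c(C(C)C)cc(OC)c(C)c1Oc1cc(C)c(OC)cc1C(C)C
F4 | step 13 | [2-isopropyl-6-(2-isopropyl-4-methoxy-5-methylphenoxy)-4-methoxy-5-methylphenyl](2,4,6-trimethoxyphenyl)iodonium acetate | COc1cc(OC)c([I+]c2c(C(C)C)cc(OC)c(C)c2Oc2cc(C)c(OC)cc2C(C)C)c(OC)c1.CC(=O)[O-]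
F5 | step 11 | [2-isopropyl-6-(2-isopropyl-4-methoxy-5-methylphenoxy)-4-methoxy-5-methylphenyl]trimethylstannane | COc1cc(C(C)C)c(Oc2c(C)c(OC)cc(C(C)C)c2[Sn](C)(C)C)cc1C
F0 | step 8 | none | none
F6 | step 5 | 2-hydroxy-3-isopropyl-5-methoxy-6-methylbenzaldehyde | COc1cc(C(C)C)c(O)c(C=O)c1C
F7 | step 5 | 3-isopropyl-5-methoxy-2-(methoxymethoxy)-6-methylbenzaldehyde | COCOc1c(C=O)c(C)c(OC)cc1C(C)C
F8 | step 5 | 3-isopropyl-5-methoxy-2-(methoxymethoxy)-6-methylphenyl formate | COCOc1c(OC=O)c(C)c(OC)cc1C(C)C
A1 | alternative 1 | methyl 5-[2-(benzyloxy)-3-isopropyl-5-methoxy-6-methylphenoxy]-2-hydroxy-6-isopropyl-3-methylbenzoate | COC(=O)c1c(O)c(C)cc(Oc2c(C)c(OC)cc(C(C)C)c2OCc2ccccc2)c1C(C)C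
A2 | alternative 1 | 1-methoxy-1,3-bis(trimethylsilyloxy)penta-1,3-diene | CC=C(O[Si](C)(C)C)C=C(OC)O[Si](C)(C)C
A3 | alternative 1 | 2-[2-(benzyloxy)-3-isopropyl-5-methoxy-6-methylphenoxy]-4-methyl-1-(trimethylsilyloxy)pent-1-en-3-one | CC(C)C(=O)C(Oc1c(C)c(OC)cc(C(C)C)c1OCc1ccccc1)=CO[Si](C)(C)C
A4 | alternative 2 | 4-methoxythymol (identical with 6) | COc1cc(C(C)C)c(O)cc1C
A5 | alternative 2 | AB phenol (identical with 17) | COc1cc(C(C)C)c(Oc2c(C)c(OC)cc(C(C)C)c2O)cc1C
A6 | alternative 3 | 4-diazo-5-isopropyl-2-methylcyclohexa-2,5-dien-1-one | CC1=CC(=[N+]=[N-])C(C(C)C)=CC1=O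
A7 | alternative 3 | 2-(benzyloxy)-3-isopropyl-5-methoxy-6-methylphenol | COc1cc(C(C)C)c(OCc2ccccc2)c(O)c1C
A8 | alternative 3 | 4-[2-(benzyloxy)-3-isopropyl-5-methoxy-6-methylphenoxy]-5-isopropyl-2-methylphenol | Cc1cc(Oc2c(C)c(OC)cc(C(C)C)c2OCc2ccccc2)c(C(C)C)cc1O
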